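Ring B is disconnected across C7–C8 and C9–C10 (eudesmane numbering), excising the unsubstituted C8–C9 ethano bridge as ethylene. The key step is a radical [4+2] annulation: a tertiary α-keto radical at C10 of a ring A bromoketone captures ethylene, and the resulting C8 radical closes ring B by 6-exo attack on C7 of a sulfonylmethyl enoate, whose sulfonyl loss unveils the 11(13)-methylene ester. It exploits the CH2–CH2 unit flanked by quaternary C10 and C7 and sets both centres. The precursor is a monocyclic 2-bromo-2-methylcyclohexanone carrying, at C5, the acylated C6 carbinol and a (Z)-2-(phenylsulfonylmethyl)enoate, assembled by asymmetric conjugate methylation and an anti-aldol.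

Key step: step 12

Remark: the eudesmane numbering of the target (C1–C15; ring A = C1–C5, C10; ring B = C5–C10) is used for every intermediate.
Assumption: the (S,R,R)-phosphoramidite/Cu(OTf)2 catalyst delivers methyl to the enone face that gives the (6R) enol ether 9, as with simple cyclohexenones; if the sense proves opposite, the mirror-image ligand is used.

Step 1
Reactants: 1 2,2-dimethoxyacetaldehyde; 2 methyl acrylate
Product: 3 methyl 3-hydroxy-4,4-dimethoxy-2-methylidenebutanoate (racemic)
Conditions: DABCO (0.5 equiv), dioxane/H2O, 25 °C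
Reagents that add atoms: none
Why: Morita–Baylis–Hillman reaction, in which the DABCO-derived ammonium enolate of the acrylate adds to the activated α,α-dialkoxy aldehyde; the racemic carbinol centre is lost in step 2.

Step 2
Reactants: 3 methyl 3-hydroxy-4,4-dimethoxy-2-methylidenebutanoate
Product: 5 methyl (2Z)-4,4-dimethoxy-2-[(phenylsulfonyl)methyl]but-2-enoate, via allylic acetate 4 (not isolated)
Conditions: Ac2O, Et3N, DMAP (cat.), CH2Cl2, 0 °C; then PhSO2Na, DMF, 25 °C
Reagents that add atoms: sodium benzenesulfinate [Na+].[O-]S(=O)c1ccccc1; acetic anhydride CC(=O)OC(C)=O (acetyl group stays only in 4)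
Why: acetylation followed by SN2' substitution (conjugate addition–elimination) of the Morita–Baylis–Hillman acetate by the S-nucleophilic sulfinate should give the thermodynamic trisubstituted allyl sulfone with the acetal carbon trans to the ester.

Step 3
Reactants: 5 methyl (2Z)-4,4-dimethoxy-2-[(phenylsulfonyl)methyl]but-2-enoate
Product: 6 methyl (2Z)-4-oxo-2-[(phenylsulfonyl)methyl]but-2-enoate
Conditions: TFA/H2O (4:1), CH2Cl2, 0 °C
Reagents that add atoms: water O
Why: acid-catalysed acetal hydrolysis should free the conjugated aldehyde without touching the ester or sulfone, the alkene geometry being retained.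

Step 4
Reactants: 7 1,4-dioxaspiro[4.5]dec-6-en-8-one
Product: 9 trimethyl{[(6R)-6-methyl-1,4-dioxaspiro[4.5]dec-7-en-8-yl]oxy}silane, via methylzinc enolate 8 (not isolated)
Conditions: Me2Zn, Cu(OTf)2 (2 mol %), (S,R,R)-BINOL-derived bis(1-phenylethyl)phosphoramidite (4 mol %), toluene, −30 °C; then TMSOTf, −30 to 0 °C
Reagents that add atoms: dimethylzinc C[Zn]C; trimethylsilyl trifluoromethanesulfonate C[Si](C)(C)OS(=O)(=O)C(F)(F)F
Why: copper-catalysed enantioselective conjugate addition of a dialkylzinc, in which the chiral phosphoramidite selects the enone face and so sets the methyl-bearing C10 as R, followed by O-silylation of the zinc enolate, which fixes the C4=C5 enolate regiochemistry.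

Step 5
Reactants: 9 trimethyl{[(6R)-6-methyl-1,4-dioxaspiro[4.5]dec-7-en-8-yl]oxy}silane; 6 methyl (2Z)-4-oxo-2-[(phenylsulfonyl)methyl]but-2-enoate
Product: 12 methyl (2Z,4S)-4-hydroxy-4-[(6R,7S)-6-methyl-8-oxo-1,4-dioxaspiro[4.5]decan-7-yl]-2-[(phenylsulfonyl)methyl]but-2-enoate, via lithium enolate 10 (not isolated), via dicyclohexylboron enolate 11 (not isolated)
Conditions: MeLi, THF, 0 °C; (c-C6H11)2BCl, −78 °C; then 6, −78 to −40 °C; pH 7 buffer
Reagents that add atoms: methyllithium [Li]C (lithium only in 10); chlorodicyclohexylborane ClB(C1CCCCC1)C1CCCCC1 (boron only in 11)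
Why: boron aldol addition through a Zimmerman–Traxler chair, in which the ring (E)-enolate gives the anti adduct (sets C6) and the aldehyde approaches C5 trans to the neighbouring C10 methyl (sets C5), the non-basic enolate leaving the acidic sulfonyl methylene alone.

Step 6
Reactants: 12 methyl (2Z,4S)-4-hydroxy-4-[(6R,7S)-6-methyl-8-oxo-1,4-dioxaspiro[4.5]decan-7-yl]-2-[(phenylsulfonyl)methyl]but-2-enoate
Product: 13 methyl (2Z,4S)-4-hydroxy-4-[(6R,7R)-6-methyl-8-methylidene-1,4-dioxaspiro[4.5]decan-7-yl]-2-[(phenylsulfonyl)methyl]but-2-enoate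
Conditions: Zn, CH2Br2, TiCl4, THF/CH2Cl2, 0 to 25 °C
Reagents that add atoms: dibromomethane BrCBr
Why: Takai–Lombardo methylenation, whose non-basic gem-dimetallic reagent should turn the C4 ketone into the C4(15) exocyclic alkene without retro-aldol or β-elimination and without touching ester, ketal or free hydroxyl.

Step 7
Reactants: 14 methyl 2-(hydroxymethyl)prop-2-enoate
Product: 15 methyl 2-{[(tert-butyldiphenylsilyl)oxy]methyl}prop-2-enoate
Conditions: TBDPSCl, imidazole, DMF, 25 °C
Reagents that add atoms: tert-butyl(chloro)diphenylsilane CC(C)(C)[Si](Cl)(c1ccccc1)c1ccccc1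
Why: imidazole-mediated silylation of the primary alcohol gives an acid-tolerant silyl ether that survives the later ketal hydrolysis.

Step 8
Reactants: 15 methyl 2-{[(tert-butyldiphenylsilyl)oxy]methyl}prop-2-enoate
Product: 16 2-{[(tert-butyldiphenylsilyl)oxy]methyl}prop-2-enoic acid
Conditions: LiOH, THF/H2O, 0 °C; then 1 M HCl to pH 3
Reagents that add atoms: lithium hydroxide [Li+].[OH-]
Why: saponification, in which hydroxide attack at the unhindered methyl ester at 0 °C should outpace conjugate addition to the α-substituted acrylate.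

Step 9
Reactants: 13 methyl (2Z,4S)-4-hydroxy-4-[(6R,7R)-6-methyl-8-methylidene-1,4-dioxaspiro[4.5]decan-7-yl]-2-[(phenylsulfonyl)methyl]but-2-enoate; 16 2-{[(tert-butyldiphenylsilyl)oxy]methyl}prop-2-enoic acid
Product: 17 methyl (2Z,4S)-4-[(2-{[(tert-butyldiphenylsilyl)oxy]methyl}prop-2-enoyl)oxy]-4-[(6R,7R)-6-methyl-8-methylidene-1,4-dioxaspiro[4.5]decan-7-yl]-2-[(phenylsulfonyl)methyl]but-2-enoate
Conditions: DIC, DMAP (cat.), CH2Cl2, 0 to 25 °C
Reagents that add atoms: none
Why: Steglich esterification of the only free hydroxyl (O6); acylating before ring B exists means O6 can never lactonise onto the C12 ester later, and the (Z)-geometry keeps that ester out of reach now.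

Step 10
Reactants: 17 the O6-acylated ketal
Product: 18 methyl (2Z,4S)-4-[(2-{[(tert-butyldiphenylsilyl)oxy]methyl}prop-2-enoyl)oxy]-4-[(1R,2R)-2-methyl-6-methylidene-3-oxocyclohexyl]-2-[(phenylsulfonyl)methyl]but-2-enoate
Conditions: PPTS, acetone/H2O (10:1), 50 °C
Reagents that add atoms: water O
Why: mild acid-catalysed transketalisation should release the C1 ketone while the TBDPS ether, the esters and the exocyclic alkene are stable to PPTS.

Step 11
Reactants: 18 the C1 ketone
Product: 20 methyl (2Z,4S)-4-[(2-{[(tert-butyldiphenylsilyl)oxy]methyl}prop-2-enoyl)oxy]-4-[(1R)-2-bromo-2-methyl-6-methylidene-3-oxocyclohexyl]-2-[(phenylsulfonyl)methyl]but-2-enoate (both C10 epimers), via trimethylsilyl enol ether 19 (not isolated)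
Conditions: TMSOTf, Et3N, CH2Cl2, 0 to 25 °C (equilibration); then NBS, THF, −78 °C
Reagents that add atoms: N-bromosuccinimide O=C1CCC(=O)N1Br; trimethylsilyl trifluoromethanesulfonate C[Si](C)(C)OS(=O)(=O)C(F)(F)F (silyl group only in 19)
Why: equilibrating soft enolisation should favour the tetrasubstituted C1=C10 silyl enol ether, which is far more nucleophilic than any alkene present and is brominated by NBS at C10; the C10 configuration is irrelevant because it becomes a radical centre.

Step 12
Reactants: 20 the C10 bromoketone; 21 ethylene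
Product: 22 methyl 6α-[(2-{[(tert-butyldiphenylsilyl)oxy]methyl}prop-2-enoyl)oxy]-1-oxo-5αH,7αH-eudesma-4(15),11(13)-dien-12-oate (10β-methyl, trans-decalin)
Conditions: ethylene (10 bar), (Bu3Sn)2 (1.1 equiv), benzene (0.01 M), hν (sun lamp, Pyrex), 30 °C
Reagents that add atoms: none
Why: Proposed new method: photolysis of (Bu3Sn)2 gives Bu3Sn radicals that abstract bromine from 20, and the electrophilic tertiary α-keto radical at C10 adds to ethylene (forming C9–C10) faster than it can attack its own electron-poor alkenes; the nucleophilic primary C8 radical then cyclises 6-exo-trig onto C7 of the enoate (forming C7–C8 and ring B), and the C11 radical expels a PhSO2 radical to unveil the C11(13) methylene, the sulfonyl radical being taken up by the ditin to continue the chain. The closest known reaction types are atom-transfer radical addition of α-bromo carbonyl compounds to ethylene and radical allylation by addition–fragmentation of allyl sulfones (radical annulation); what is new is their union with ethylene as the two-carbon partner on a substrate of this kind. Ring B closes in the 6-exo-trig mode through a chair transition state. C10 is controlled by C5: allylic strain against the C4 methylene and the C10 methyl holds the C5 side chain axial, so ethylene enters anti to it (C9 trans to C6, methyl β); C7 is controlled by C6 through the chair, in which the C6 acyloxy group and the C7–C11 bond both sit equatorial (7α-H). The step needs ethylene capture to beat reduction or dimerisation of the C10 radical, and 6-exo attack on C7 to beat attack on C15 or on the O6 acrylate; ethylene pressure, high dilution, the absence of a hydrogen donor and the polarity match between the alkyl radical and the enoate should secure this.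

Step 13
Reactants: 22 the 1-oxo bicycle
Product: 23 methyl 6α-[(2-{[(tert-butyldiphenylsilyl)oxy]methyl}prop-2-enoyl)oxy]-1β-hydroxy-5αH,7αH-eudesma-4(15),11(13)-dien-12-oate
Conditions: NaBH4, CeCl3·7H2O, MeOH, −40 °C
Reagents that add atoms: none
Why: Luche-type carbonyl reduction, in which axial hydride delivery from the α face (opposite the axial 10β-methyl) should give the equatorial 1β-alcohol while both acrylate esters are spared.

Step 14
Reactants: 23 the 1β-alcohol
Product: 24 methyl 6α-[(2-{[(tert-butyldiphenylsilyl)oxy]methyl}prop-2-enoyl)oxy]-1β,3α-dihydroxy-5αH,7αH-eudesma-4(15),11(13)-dien-12-oate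
Conditions: SeO2 (0.5 equiv), t-BuOOH (3 equiv), CH2Cl2, 25 °C
Reagents that add atoms: tert-butyl hydroperoxide CC(C)(C)OO (oxygen delivered through SeO2)
Why: SeO2 allylic hydroxylation (ene reaction, then [2,3]-sigmatropic shift) should attack only the electron-rich C4(15) alkene, at the C3 methylene in preference to the hindered C5 methine, and is expected to deliver oxygen axially (3α); this centre is reset in steps 15 and 16.

Step 15
Reactants: 24 the 1β,3α-diol
Product: 25 methyl 6α-[(2-{[(tert-butyldiphenylsilyl)oxy]methyl}prop-2-enoyl)oxy]-1β-hydroxy-3-oxo-5αH,7αH-eudesma-4(15),11(13)-dien-12-oate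
Conditions: MnO2 (activated, excess), CH2Cl2, 25 °C
Reagents that add atoms: none
Why: MnO2 oxidation is selective for the allylic C3 alcohol over the saturated C1 alcohol, so no 1,3-diketone can form; the β-hydroxy enone is carried on at once.

Step 16
Reactants: 25 the 3-oxo compound
Product: 26 methyl 6α-[(2-{[(tert-butyldiphenylsilyl)oxy]methyl}prop-2-enoyl)oxy]-1β,3β-dihydroxy-5αH,7αH-eudesma-4(15),11(13)-dien-12-oate
Conditions: NaBH4, CeCl3·7H2O, MeOH, −78 °C
Reagents that add atoms: none
Why: Luche 1,2-reduction of the α-methylene ketone, in which axial hydride attack from the α face should give the equatorial 3β-alcohol (cis to the 1β-hydroxyl).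

Step 17
Reactants: 26 the silyl-protected diol
Product: 27 methyl 1β,3β-dihydroxy-6α-{[2-(hydroxymethyl)prop-2-enoyl]oxy}-5αH,7αH-eudesma-4(15),11(13)-dien-12-oate (CNP0247525.1)
Conditions: HF·pyridine, THF, 0 to 25 °C
Reagents that add atoms: none
Why: fluoride-mediated cleavage of the primary TBDPS ether under mildly acidic conditions should leave both acrylate esters and the allylic alcohols untouched.

Compound list
1 | 2,2-dimethoxyacetaldehyde | COC(OC)C=O | starting material
2 | methyl acrylate | C=CC(=O)OC | starting material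
3 | methyl 3-hydroxy-4,4-dimethoxy-2-methylidenebutanoate (racemic) | COC(OC)C(O)C(=C)C(=O)OC | intermediate
4 | methyl 3-acetoxy-4,4-dimethoxy-2-methylidenebutanoate (allylic acetate) | COC(OC)C(OC(C)=O)C(=C)C(=O)OC | intermediate
5 | methyl (2Z)-4,4-dimethoxy-2-[(phenylsulfonyl)methyl]but-2-enoate | COC(OC)/C=C(/C(=O)OC)CS(=O)(=O)c1ccccc1 | intermediate
6 | methyl (2Z)-4-oxo-2-[(phenylsulfonyl)methyl]but-2-enoate | O=C/C=C(/C(=O)OC)CS(=O)(=O)c1ccccc1 | intermediate
7 | 1,4-dioxaspiro[4.5]dec-6-en-8-one | O=C1C=CC2(CC1)OCCO2 | starting material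
8 | methylzinc (6R)-6-methyl-1,4-dioxaspiro[4.5]dec-7-en-8-olate (methylzinc enolate) | C[Zn]OC1=C[C@@H](C)C2(CC1)OCCO2 | intermediate
9 | trimethyl{[(6R)-6-methyl-1,4-dioxaspiro[4.5]dec-7-en-8-yl]oxy}silane | C[Si](C)(C)OC1=C[C@@H](C)C2(CC1)OCCO2 | intermediate
10 | lithium (6R)-6-methyl-1,4-dioxaspiro[4.5]dec-7-en-8-olate (lithium enolate) | [Li]OC1=C[C@@H](C)C2(CC1)OCCO2 | intermediate
11 | dicyclohexyl{[(6R)-6-methyl-1,4-dioxaspiro[4.5]dec-7-en-8-yl]oxy}borane (dicyclohexylboron enolate) | C1CCC(CC1)B(OC1=C[C@@H](C)C2(CC1)OCCO2)C1CCCCC1 | intermediate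
12 | methyl (2Z,4S)-4-hydroxy-4-[(6R,7S)-6-methyl-8-oxo-1,4-dioxaspiro[4.5]decan-7-yl]-2-[(phenylsulfonyl)methyl]but-2-enoate | O[C@@H](/C=C(/C(=O)OC)CS(=O)(=O)c1ccccc1)[C@H]1C(=O)CCC2(OCCO2)[C@@H]1C | intermediate
13 | methyl (2Z,4S)-4-hydroxy-4-[(6R,7R)-6-methyl-8-methylidene-1,4-dioxaspiro[4.5]decan-7-yl]-2-[(phenylsulfonyl)methyl]but-2-enoate | O[C@@H](/C=C(/C(=O)OC)CS(=O)(=O)c1ccccc1)[C@H]1C(=C)CCC2(OCCO2)[C@@H]1C | intermediate
14 | methyl 2-(hydroxymethyl)prop-2-enoate | C=C(CO)C(=O)OC | starting material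
15 | methyl 2-{[(tert-butyldiphenylsilyl)oxy]methyl}prop-2-enoate | C=C(CO[Si](c1ccccc1)(c1ccccc1)C(C)(C)C)C(=O)OC | intermediate
16 | 2-{[(tert-butyldiphenylsilyl)oxy]methyl}prop-2-enoic acid | C=C(CO[Si](c1ccccc1)(c1ccccc1)C(C)(C)C)C(=O)O | intermediate
17 | methyl (2Z,4S)-4-[(2-{[(tert-butyldiphenylsilyl)oxy]methyl}prop-2-enoyl)oxy]-4-[(6R,7R)-6-methyl-8-methylidene-1,4-dioxaspiro[4.5]decan-7-yl]-2-[(phenylsulfonyl)methyl]but-2-enoate | C=C(CO[Si](c1ccccc1)(c1ccccc1)C(C)(C)C)C(=O)O[C@@H](/C=C(/C(=O)OC)CS(=O)(=O)c1ccccc1)[C@H]1C(=C)CCC2(OCCO2)[C@@H]1C | intermediate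
18 | methyl (2Z,4S)-4-[(2-{[(tert-butyldiphenylsilyl)oxy]methyl}prop-2-enoyl)oxy]-4-[(1R,2R)-2-methyl-6-methylidene-3-oxocyclohexyl]-2-[(phenylsulfonyl)methyl]but-2-enoate | C=C(CO[Si](c1ccccc1)(c1ccccc1)C(C)(C)C)C(=O)O[C@@H](/C=C(/C(=O)OC)CS(=O)(=O)c1ccccc1)[C@H]1C(=C)CCC(=O)[C@@H]1C | intermediate
19 | methyl (2Z,4S)-4-[(2-{[(tert-butyldiphenylsilyl)oxy]methyl}prop-2-enoyl)oxy]-4-[(1S)-2-methyl-6-methylidene-3-[(trimethylsilyl)oxy]cyclohex-2-en-1-yl]-2-[(phenylsulfonyl)methyl]but-2-enoate (C1=C10 trimethylsilyl enol ether of 18) | C=C(CO[Si](c1ccccc1)(c1ccccc1)C(C)(C)C)C(=O)O[C@@H](/C=C(/C(=O)OC)CS(=O)(=O)c1ccccc1)[C@H]1C(=C)CCC(O[Si](C)(C)C)=C1C | intermediate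
20 | methyl (2Z,4S)-4-[(2-{[(tert-butyldiphenylsilyl)oxy]methyl}prop-2-enoyl)oxy]-4-[(1R)-2-bromo-2-methyl-6-methylidene-3-oxocyclohexyl]-2-[(phenylsulfonyl)methyl]but-2-enoate (C10 bromoketone, both C10 epimers) | C=C(CO[Si](c1ccccc1)(c1ccccc1)C(C)(C)C)C(=O)O[C@@H](/C=C(/C(=O)OC)CS(=O)(=O)c1ccccc1)[C@H]1C(=C)CCC(=O)C1(C)Br | intermediate
21 | ethylene | C=C | starting material
22 | methyl 6α-[(2-{[(tert-butyldiphenylsilyl)oxy]methyl}prop-2-enoyl)oxy]-1-oxo-5αH,7αH-eudesma-4(15),11(13)-dien-12-oate | C=C(CO[Si](c1ccccc1)(c1ccccc1)C(C)(C)C)C(=O)O[C@@H]1[C@H]2C(=C)CCC(=O)[C@]2(C)CC[C@H]1C(=C)C(=O)OC | intermediate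
23 | methyl 6α-[(2-{[(tert-butyldiphenylsilyl)oxy]methyl}prop-2-enoyl)oxy]-1β-hydroxy-5αH,7αH-eudesma-4(15),11(13)-dien-12-oate | C=C(CO[Si](c1ccccc1)(c1ccccc1)C(C)(C)C)C(=O)O[C@@H]1[C@H]2C(=C)CC[C@@H](O)[C@]2(C)CC[C@H]1C(=C)C(=O)OC | intermediate
24 | methyl 6α-[(2-{[(tert-butyldiphenylsilyl)oxy]methyl}prop-2-enoyl)oxy]-1β,3α-dihydroxy-5αH,7αH-eudesma-4(15),11(13)-dien-12-oate | C=C(CO[Si](c1ccccc1)(c1ccccc1)C(C)(C)C)C(=O)O[C@@H]1[C@H]2C(=C)[C@H](O)C[C@@H](O)[C@]2(C)CC[C@H]1C(=C)C(=O)OC | intermediate
25 | methyl 6α-[(2-{[(tert-butyldiphenylsilyl)oxy]methyl}prop-2-enoyl)oxy]-1β-hydroxy-3-oxo-5αH,7αH-eudesma-4(15),11(13)-dien-12-oate | C=C(CO[Si](c1ccccc1)(c1ccccc1)C(C)(C)C)C(=O)O[C@@H]1[C@H]2C(=C)C(=O)C[C@@H](O)[C@]2(C)CC[C@H]1C(=C)C(=O)OC | intermediate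
26 | methyl 6α-[(2-{[(tert-butyldiphenylsilyl)oxy]methyl}prop-2-enoyl)oxy]-1β,3β-dihydroxy-5αH,7αH-eudesma-4(15),11(13)-dien-12-oate | C=C(CO[Si](c1ccccc1)(c1ccccc1)C(C)(C)C)C(=O)O[C@@H]1[C@H]2C(=C)[C@@H](O)C[C@@H](O)[C@]2(C)CC[C@H]1C(=C)C(=O)OC | intermediate
27 | methyl 1β,3β-dihydroxy-6α-{[2-(hydroxymethyl)prop-2-enoyl]oxy}-5αH,7αH-eudesma-4(15),11(13)-dien-12-oate (CNP0247525.1) | C=C(CO)C(=O)O[C@@H]1[C@H]2C(=C)[C@@H](O)C[C@@H](O)[C@]2(C)CC[C@H]1C(=C)C(=O)OC | target

Total step count: 17 (three steps for aldehyde 6, two for acid 16, twelve on the main line from 7).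
Longest linear sequence: 14 steps (steps 1, 2, 3, 5, 6, 9, 10, 11, 12, 13, 14, 15, 16, 17).

Steps most likely to fail

1. Step 12 (Proposed new method). The C10 radical may be reduced or may dimerise before it captures ethylene, ethylene may telomerise, the C8 radical may close onto C15 instead of C7, or tin radicals may attack the allyl sulfone directly. The fallback uses known polar chemistry and sets out from ketone 18. Its silyl enol ether 19 is made as in step 11 but isolated, and a Lewis-acid-mediated Mukaiyama–Michael addition to nitroethylene (SnCl4, CH2Cl2, −78 °C, aqueous work-up) should give the C10 2-nitroethyl ketone F1, with the new chain trans to the C5 side chain. DBU (MeCN, 0 °C) then forms the nitronate, which is more acidic than the sulfonyl methylene and should close ring B by 6-exo conjugate addition to C7 with loss of benzenesulfinate, giving the 8-nitro bicycle F2. Radical denitration (Bu3SnH, AIBN, toluene, 100 °C) comes back to the route at 22.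

2. Step 11. Enolisation may run towards C2 instead of C10, and the tertiary bromide may lose HBr. The fallback sets out from ketone 18: acid-catalysed enol acetylation (isopropenyl acetate, TsOH cat., 60 °C) gives the tetrasubstituted C1=C10 enol acetate F3, a stable compound that can be separated from its C1=C2 regioisomer by chromatography. NBS in aqueous THF at 0 °C then brominates it at C10 and comes back to the route at 20.

3. Step 9. Acylation of the flanked allylic alcohol may be slow, so that DMAP adds to the acrylic acid or the alkoxide displaces sulfinate at C13. The fallback sets out from alcohol 13 and builds the acyl group on the substrate instead: the small, reactive acryloyl chloride (Et3N, CH2Cl2, −78 °C) gives the acrylate ester F4, a Morita–Baylis–Hillman hydroxymethylation (aqueous formaldehyde, DABCO, dioxane, 25 °C) gives the 2-(hydroxymethyl)acrylate ester F5, and silylation (TBDPSCl, imidazole, DMF) comes back to the route at 17.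

Further compounds
F1 | step 12 | C10 2-nitroethyl ketone (18 bearing CH2CH2NO2 at C10, trans to the C5 side chain) | C=C(CO[Si](c1ccccc1)(c1ccccc1)C(C)(C)C)C(=O)O[C@@H](/C=C(/C(=O)OC)CS(=O)(=O)c1ccccc1)[C@H]1C(=C)CCC(=O)[C@]1(C)CC[N+](=O)[O-]
F2 | step 12 | 8-nitro bicycle (22 bearing NO2 at C8, both C8 epimers) | C=C(CO[Si](c1ccccc1)(c1ccccc1)C(C)(C)C)C(=O)O[C@@H]1[C@H]2C(=C)CCC(=O)[C@]2(C)CC([N+](=O)[O-])[C@H]1C(=C)C(=O)OC
F3 | step 11 | C1=C10 enol acetate of 18 | C=C(CO[Si](c1ccccc1)(c1ccccc1)C(C)(C)C)C(=O)O[C@@H](/C=C(/C(=O)OC)CS(=O)(=O)c1ccccc1)[C@H]1C(=C)CCC(OC(C)=O)=C1C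
F4 | step 9 | acrylate ester of 13 | C=CC(=O)O[C@@H](/C=C(/C(=O)OC)CS(=O)(=O)c1ccccc1)[C@H]1C(=C)CCC2(OCCO2)[C@@H]1C
F5 | step 9 | 2-(hydroxymethyl)acrylate ester of 13 | C=C(CO)C(=O)O[C@@H](/C=C(/C(=O)OC)CS(=O)(=O)c1ccccc1)[C@H]1C(=C)CCC2(OCCO2)[C@@H]1C
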